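**Strategy**

Everything rests on opening ring B, the 2,4-disubstituted furan (O1; C2 carrying the CH2 link to C3 of ring A; C3–H; C4 carrying the side chain; C5–H), at its C3–C4 and O1–C2 bonds. One operation catalysed by Ph3PAuCl/AgBF4 turns an acyclic precursor, a racemic ethyl 3-(propargyloxy)acrylate with the 3-furyl ring on the carbinol carbon and a free alkyne terminus, into ethyl 5-(furan-3-ylmethyl)furan-3-carboxylate by propargyl Claisen shift and cycloisomerisation of the 2-formyl-3,4-dienoate so formed. The C4 ester is then extended to an (E)-enal, joined to an (S)-sulfone by Julia–Kocienski olefination, and the tetronic acid is attached last by aldol condensation and demethylation.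

Key step: step 3

Remark: CIP analysis of the target SMILES gives (S) at the side-chain stereocentre, (Z) at the ylidene and (E,E) in the diene; compounds 2, 4, 10, 13, 15 and 24 are taken as purchased.

**Route**

Step 1
Reactants: 1 3-furaldehyde; 2 ethynylmagnesium bromide
Product: 3 1-(furan-3-yl)prop-2-yn-1-ol (racemic)
Conditions: THF, 0 °C to rt; aq NH4Cl
Reagents that add atoms: none
Why: Grignard 1,2-addition of the alkynyl nucleophile to the aldehyde should give the propargylic alcohol as a racemate, which is acceptable because this centre is erased in step 3.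

Step 2
Reactants: 3 1-(furan-3-yl)prop-2-yn-1-ol; 4 ethyl propiolate
Product: 5 ethyl (2E)-3-{[1-(furan-3-yl)prop-2-yn-1-yl]oxy}prop-2-enoate (racemic)
Conditions: DABCO (10 mol %), CH2Cl2, 0 °C to rt
Reagents that add atoms: none
Why: Amine-catalysed oxa-Michael addition: DABCO adds to the propiolate, the resulting zwitterion deprotonates the alcohol, and alkoxide addition followed by loss of the amine should give the (E)-β-alkoxyacrylate without touching the terminal alkyne or the furan.

Step 3
Reactants: 5 ethyl (2E)-3-{[1-(furan-3-yl)prop-2-yn-1-yl]oxy}prop-2-enoate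
Product: 7 ethyl 5-(furan-3-ylmethyl)furan-3-carboxylate, via allenyl formyl ester 6 (not isolated)
Conditions: Ph3PAuCl (2 mol %), AgBF4 (2 mol %), CH2Cl2, rt
Reagents that add atoms: none
Why: The cationic monovalent gold complex Ph3PAu+ BF4− coordinates the terminal alkyne of 5, the acrylate α-carbon attacks the alkyne terminus through a six-membered array, and C–O cleavage completes a propargyl Claisen [3,3] shift that forms the C3–C4 bond of ring B and gives 6. The closest known reaction type is the propargyl Claisen rearrangement/heterocyclisation cascade of 3-(propargyloxy)acrylates to furan-3-carboxylates under cationic monovalent gold catalysis. Ring B then closes by 5-exo-dig attack of the enolised formyl oxygen on the activated central allene carbon (O1–C2 bond), and protodeauration should leave the aromatic furan with the former carbinol carbon as the inter-ring CH2. No stereocentre is created, and the racemic carbinol centre of 5 and the allene axis of 6 are both erased, so no stereocontrol is required. Regiochemistry is fixed by the substrate: the unsubstituted alkyne terminus becomes C3–H, the acrylate β-CH becomes C5–H and the ester ends on C4. The step needs closure through the formyl oxygen and not the ester carbonyl, which the much higher enol content of the aldehyde in the 1,3-dicarbonyl unit should secure, and the neutral room-temperature conditions spare the acid-sensitive 3-furyl ring.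

Step 4
Reactants: 7 ethyl 5-(furan-3-ylmethyl)furan-3-carboxylate
Product: 8 [5-(furan-3-ylmethyl)furan-3-yl]methanol
Conditions: LiAlH4, Et2O, 0 °C; H2O
Reagents that add atoms: none
Why: LiAlH4 reduction of the ester should give the primary alcohol, and both furan rings are inert to hydride.

Step 5
Reactants: 8 [5-(furan-3-ylmethyl)furan-3-yl]methanol
Product: 9 4-(bromomethyl)-2-(furan-3-ylmethyl)furan
Conditions: CBr4, PPh3, CH2Cl2, 0 °C; used at once
Reagents that add atoms: carbon tetrabromide, BrC(Br)(Br)Br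
Why: The Appel reaction converts the alcohol through its alkoxyphosphonium bromide by SN2 displacement under neutral conditions, which avoids the acid that would endanger the difurylmethane unit.

Step 6
Reactants: 9 4-(bromomethyl)-2-(furan-3-ylmethyl)furan; 10 N-tert-butylethanimine
Product: 12 3-[5-(furan-3-ylmethyl)furan-3-yl]propanal, via homologated N-tert-butyl aldimine 11 (not isolated)
Conditions: LiN(i-Pr)2, THF, 0 °C (10); then 9, −78 °C to 0 °C; then aq oxalic acid, rt
Reagents that add atoms: water, O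
Why: Aza-enolate (metalloenamine) alkylation: the lithiated aldimine should displace the reactive furylmethyl bromide, and mild aqueous acid hydrolysis of 11 releases the aldehyde, so the two-carbon homologation needs no redox step.

Step 7
Reactants: 12 3-[5-(furan-3-ylmethyl)furan-3-yl]propanal; 13 2-(triphenyl-λ5-phosphanylidene)propanal
Product: 14 (2E)-5-[5-(furan-3-ylmethyl)furan-3-yl]-2-methylpent-2-enal
Conditions: toluene, 80 °C
Reagents that add atoms: none
Why: Wittig olefination with the stabilised formyl ylide should give the trisubstituted (E)-enal selectively, and the ylide is too unreactive to attack the conjugated aldehyde product.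

Step 8
Reactants: 15 (2R)-3-bromo-2-methylpropan-1-ol
Product: 16 [(2R)-3-bromo-2-methylpropoxy](tert-butyl)diphenylsilane
Conditions: t-BuPh2SiCl, imidazole, CH2Cl2, rt
Reagents that add atoms: tert-butyl(chloro)diphenylsilane, CC(C)(C)[Si](Cl)(c1ccccc1)c1ccccc1
Why: Imidazole-promoted silylation of the primary alcohol installs a base-stable, fluoride-labile ether and leaves the stereocentre untouched.

Step 9
Reactants: 16 [(2R)-3-bromo-2-methylpropoxy](tert-butyl)diphenylsilane
Product: 18 (3S)-4-[(tert-butyldiphenylsilyl)oxy]-3-methylbutan-1-ol, via Grignard reagent 17 (not isolated)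
Conditions: Mg (I2 cat.), THF, 45 °C; then CH2O (gas, from cracked paraformaldehyde), 0 °C to rt; aq NH4Cl
Reagents that add atoms: formaldehyde, C=O; magnesium, [Mg] (retained only in 17)
Why: Grignard formation and hydroxymethylation with formaldehyde add the one missing carbon with the oxygen at the unbranched end by construction; the stereocentre is β to the metal-bearing carbon and cannot epimerise, and the descriptor changes from R to S only because the substituent priorities change.

Step 10
Reactants: 18 (3S)-4-[(tert-butyldiphenylsilyl)oxy]-3-methylbutan-1-ol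
Product: 19 5-({(3S)-4-[(tert-butyldiphenylsilyl)oxy]-3-methylbutyl}sulfanyl)-1-phenyl-1H-tetrazole
Conditions: 1-phenyl-1H-tetrazole-5-thiol, PPh3, DIAD, THF, 0 °C to rt
Reagents that add atoms: 1-phenyl-1H-tetrazole-5-thiol, Sc1nnnn1-c1ccccc1
Why: Mitsunobu thioetherification: the alkoxyphosphonium ion of the unhindered primary alcohol is displaced in SN2 fashion by the acidic tetrazolethiol at a carbon remote from the stereocentre.

Step 11
Reactants: 19 5-({(3S)-4-[(tert-butyldiphenylsilyl)oxy]-3-methylbutyl}sulfanyl)-1-phenyl-1H-tetrazole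
Product: 20 5-({(3S)-4-[(tert-butyldiphenylsilyl)oxy]-3-methylbutyl}sulfonyl)-1-phenyl-1H-tetrazole
Conditions: (NH4)6Mo7O24·4H2O (10 mol %), 30% H2O2, EtOH, 0 °C to rt
Reagents that add atoms: hydrogen peroxide, OO
Why: Peroxide oxidation catalysed by (NH4)6Mo7O24 should take the sulfide through the sulfoxide to the sulfone; this fragment holds no alkene or furan, and the silyl ether tolerates the conditions.

Step 12
Reactants: 14 (2E)-5-[5-(furan-3-ylmethyl)furan-3-yl]-2-methylpent-2-enal; 20 5-({(3S)-4-[(tert-butyldiphenylsilyl)oxy]-3-methylbutyl}sulfonyl)-1-phenyl-1H-tetrazole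
Product: 21 tert-butyl({(2S,4E,6E)-9-[5-(furan-3-ylmethyl)furan-3-yl]-2,6-dimethylnona-4,6-dien-1-yl}oxy)diphenylsilane
Conditions: KN(SiMe3)2, DME, −60 °C (20); then 14, −60 °C to rt; aq NH4Cl
Reagents that add atoms: none
Why: Julia–Kocienski olefination: the potassium sulfonyl carbanion adds 1,2 to the enal, and Smiles rearrangement with loss of SO2 and the tetrazololate should give the new disubstituted alkene with E preference, which the phenyltetrazolyl sulfone with a potassium counter-ion in DME favours; the (S)-centre lies two carbons from the carbanion and is not affected.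

Step 13
Reactants: 21 tert-butyl({(2S,4E,6E)-9-[5-(furan-3-ylmethyl)furan-3-yl]-2,6-dimethylnona-4,6-dien-1-yl}oxy)diphenylsilane
Product: 22 (2S,4E,6E)-9-[5-(furan-3-ylmethyl)furan-3-yl]-2,6-dimethylnona-4,6-dien-1-ol
Conditions: Bu4NF, THF, 0 °C to rt; H2O
Reagents that add atoms: none
Why: Fluoride-induced silyl ether cleavage, driven by the strong Si–F bond, is mild enough for the diene and both furans.

Step 14
Reactants: 22 (2S,4E,6E)-9-[5-(furan-3-ylmethyl)furan-3-yl]-2,6-dimethylnona-4,6-dien-1-ol
Product: 23 (2S,4E,6E)-9-[5-(furan-3-ylmethyl)furan-3-yl]-2,6-dimethylnona-4,6-dienal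
Conditions: Dess–Martin periodinane, pyridine, CH2Cl2, 0 °C to rt; used directly
Reagents that add atoms: none
Why: Pyridine-buffered Dess–Martin oxidation should give the aldehyde without acid, over-oxidation or enolisation of the α-stereocentre.

Step 15
Reactants: 24 4-hydroxy-3-methylfuran-2(5H)-one (3-methyltetronic acid)
Product: 25 4-methoxy-3-methylfuran-2(5H)-one
Conditions: Me2SO4, K2CO3, acetone, reflux
Reagents that add atoms: dimethyl sulfate, COS(=O)(=O)OC
Why: O-Alkylation of the vinylogous acid with a hard electrophile masks the acidic hydroxyl as the 4-methoxy butenolide and makes C5 metalation possible.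

Step 16
Reactants: 23 (2S,4E,6E)-9-[5-(furan-3-ylmethyl)furan-3-yl]-2,6-dimethylnona-4,6-dienal; 25 4-methoxy-3-methylfuran-2(5H)-one
Product: 26 5-{(2S,4E,6E)-9-[5-(furan-3-ylmethyl)furan-3-yl]-1-hydroxy-2,6-dimethylnona-4,6-dien-1-yl}-4-methoxy-3-methylfuran-2(5H)-one (diastereomer mixture at C5 and C1′)
Conditions: LiN(i-Pr)2, THF, −78 °C (25, slight excess over base); then 23, −78 °C; aq NH4Cl at −78 °C
Reagents that add atoms: none
Why: Vinylogous aldol addition: kinetic deprotonation of 25 at C5 gives a 2-oxidofuran that should add through C5 to the aldehyde at −78 °C faster than it enolises the α-methyl aldehyde; the two new centres need no control because step 17 removes both.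

Step 17
Reactants: 26 5-{(2S,4E,6E)-9-[5-(furan-3-ylmethyl)furan-3-yl]-1-hydroxy-2,6-dimethylnona-4,6-dien-1-yl}-4-methoxy-3-methylfuran-2(5H)-one
Product: 28 (5Z)-5-{(2S,4E,6E)-9-[5-(furan-3-ylmethyl)furan-3-yl]-2,6-dimethylnona-4,6-dien-1-ylidene}-4-methoxy-3-methylfuran-2(5H)-one, via secondary mesylate 27 (not isolated)
Conditions: MsCl, Et3N, CH2Cl2, 0 °C; then DBU, rt
Reagents that add atoms: methanesulfonyl chloride, CS(=O)(=O)Cl (retained only in 27)
Why: Mesylation and DBU-induced E1cB elimination through the acidic C5 position should give the exocyclic alkene as the thermodynamically preferred (Z)-isomer, with the chain syn to the ring oxygen and away from the C4 methoxy group; the allylic (S)-centre takes no part.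

Step 18
Reactants: 28 (5Z)-5-{(2S,4E,6E)-9-[5-(furan-3-ylmethyl)furan-3-yl]-2,6-dimethylnona-4,6-dien-1-ylidene}-4-methoxy-3-methylfuran-2(5H)-one
Product: 29 (5Z)-5-{(2S,4E,6E)-9-[5-(furan-3-ylmethyl)furan-3-yl]-2,6-dimethylnona-4,6-dien-1-ylidene}-4-hydroxy-3-methylfuran-2(5H)-one (CNP0222779.1)
Conditions: sodium propane-1-thiolate, DMF, rt; then cold dilute aq HCl to pH 3
Reagents that add atoms: none
Why: Thiolate O-demethylation: the soft thiolate should attack the methyl carbon of the vinylogous ester in SN2 fashion and release the stabilised tetronate anion, which brief cold acidification protonates without harming the furans or alkenes.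

**Compound list**

1 | 3-furaldehyde | O=Cc1ccoc1 | starting material
2 | ethynylmagnesium bromide | C#C[Mg]Br | starting material
3 | 1-(furan-3-yl)prop-2-yn-1-ol (racemic) | OC(C#C)c1ccoc1 | intermediate
4 | ethyl propiolate | C#CC(=O)OCC | starting material
5 | ethyl (2E)-3-{[1-(furan-3-yl)prop-2-yn-1-yl]oxy}prop-2-enoate (racemic) | CCOC(=O)/C=C/OC(C#C)c1ccoc1 | intermediate
6 | ethyl 2-formyl-5-(furan-3-yl)penta-3,4-dienoate | CCOC(=O)C(C=O)C=C=Cc1ccoc1 | intermediate
7 | ethyl 5-(furan-3-ylmethyl)furan-3-carboxylate | CCOC(=O)c1coc(Cc2ccoc2)c1 | intermediate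
8 | [5-(furan-3-ylmethyl)furan-3-yl]methanol | OCc1coc(Cc2ccoc2)c1 | intermediate
9 | 4-(bromomethyl)-2-(furan-3-ylmethyl)furan | BrCc1coc(Cc2ccoc2)c1 | intermediate
10 | N-tert-butylethanimine | CC=NC(C)(C)C | starting material
11 | N-tert-butyl-3-[5-(furan-3-ylmethyl)furan-3-yl]propan-1-imine | CC(C)(C)N=CCCc1coc(Cc2ccoc2)c1 | intermediate
12 | 3-[5-(furan-3-ylmethyl)furan-3-yl]propanal | O=CCCc1coc(Cc2ccoc2)c1 | intermediate
13 | 2-(triphenyl-λ5-phosphanylidene)propanal | CC(C=O)=P(c1ccccc1)(c1ccccc1)c1ccccc1 | starting material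
14 | (2E)-5-[5-(furan-3-ylmethyl)furan-3-yl]-2-methylpent-2-enal | O=C/C(C)=C/CCc1coc(Cc2ccoc2)c1 | intermediate
15 | (2R)-3-bromo-2-methylpropan-1-ol | OC[C@@H](C)CBr | starting material
16 | [(2R)-3-bromo-2-methylpropoxy](tert-butyl)diphenylsilane | CC(C)(C)[Si](c1ccccc1)(c1ccccc1)OC[C@@H](C)CBr | intermediate
17 | {(2R)-3-[(tert-butyldiphenylsilyl)oxy]-2-methylpropyl}magnesium bromide | CC(C)(C)[Si](c1ccccc1)(c1ccccc1)OC[C@@H](C)C[Mg]Br | intermediate
18 | (3S)-4-[(tert-butyldiphenylsilyl)oxy]-3-methylbutan-1-ol | CC(C)(C)[Si](c1ccccc1)(c1ccccc1)OC[C@@H](C)CCO | intermediate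
19 | 5-({(3S)-4-[(tert-butyldiphenylsilyl)oxy]-3-methylbutyl}sulfanyl)-1-phenyl-1H-tetrazole | CC(C)(C)[Si](c1ccccc1)(c1ccccc1)OC[C@@H](C)CCSc1nnnn1-c1ccccc1 | intermediate
20 | 5-({(3S)-4-[(tert-butyldiphenylsilyl)oxy]-3-methylbutyl}sulfonyl)-1-phenyl-1H-tetrazole | CC(C)(C)[Si](c1ccccc1)(c1ccccc1)OC[C@@H](C)CCS(=O)(=O)c1nnnn1-c1ccccc1 | intermediate
21 | tert-butyl({(2S,4E,6E)-9-[5-(furan-3-ylmethyl)furan-3-yl]-2,6-dimethylnona-4,6-dien-1-yl}oxy)diphenylsilane | CC(C)(C)[Si](c1ccccc1)(c1ccccc1)OC[C@@H](C)C/C=C/C(C)=C/CCc1coc(Cc2ccoc2)c1 | intermediate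
22 | (2S,4E,6E)-9-[5-(furan-3-ylmethyl)furan-3-yl]-2,6-dimethylnona-4,6-dien-1-ol | OC[C@@H](C)C/C=C/C(C)=C/CCc1coc(Cc2ccoc2)c1 | intermediate
23 | (2S,4E,6E)-9-[5-(furan-3-ylmethyl)furan-3-yl]-2,6-dimethylnona-4,6-dienal | O=C[C@@H](C)C/C=C/C(C)=C/CCc1coc(Cc2ccoc2)c1 | intermediate
24 | 4-hydroxy-3-methylfuran-2(5H)-one (3-methyltetronic acid) | CC1=C(O)COC1=O | starting material
25 | 4-methoxy-3-methylfuran-2(5H)-one | COC1=C(C)C(=O)OC1 | intermediate
26 | 5-{(2S,4E,6E)-9-[5-(furan-3-ylmethyl)furan-3-yl]-1-hydroxy-2,6-dimethylnona-4,6-dien-1-yl}-4-methoxy-3-methylfuran-2(5H)-one | COC1=C(C)C(=O)OC1C(O)[C@@H](C)C/C=C/C(C)=C/CCc1coc(Cc2ccoc2)c1 | intermediate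
27 | (2S,4E,6E)-9-[5-(furan-3-ylmethyl)furan-3-yl]-1-(3-methoxy-4-methyl-5-oxo-2,5-dihydrofuran-2-yl)-2,6-dimethylnona-4,6-dien-1-yl methanesulfonate | COC1=C(C)C(=O)OC1C(OS(C)(=O)=O)[C@@H](C)C/C=C/C(C)=C/CCc1coc(Cc2ccoc2)c1 | intermediate
28 | (5Z)-5-{(2S,4E,6E)-9-[5-(furan-3-ylmethyl)furan-3-yl]-2,6-dimethylnona-4,6-dien-1-ylidene}-4-methoxy-3-methylfuran-2(5H)-one | CC1=C(OC)/C(=C/[C@@H](C)C/C=C/C(C)=C/CCc2coc(Cc3ccoc3)c2)OC1=O | intermediate
29 | (5Z)-5-{(2S,4E,6E)-9-[5-(furan-3-ylmethyl)furan-3-yl]-2,6-dimethylnona-4,6-dien-1-ylidene}-4-hydroxy-3-methylfuran-2(5H)-one | CC1=C(O)/C(=C/[C@@H](C)C/C=C/C(C)=C/CCc2coc(Cc3ccoc3)c2)OC1=O | target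

**Step count and risks**

Total step count: 18. Longest linear sequence: 13 steps (1–7, 12–14, 16–18).

Steps most likely to fail:

Step 3. The cationic gold catalyst may ionise the furyl-activated propargylic C–O bond before the sigmatropic shift, may be sequestered by the terminal alkyne as an acetylide, or the allene may close through the wrong oxygen. The fallback does not build ring B but buys it and makes the bond between the inter-ring CH2 and C2 of ring B by cross-coupling. It sets out from 1: NaBH4 in MeOH gives furan-3-ylmethanol F1, PBr3 in Et2O at 0 °C gives 3-(bromomethyl)furan F2, and Zn dust with LiCl in THF gives (furan-3-ylmethyl)zinc bromide F3. Negishi coupling of F3 with purchased ethyl 5-bromofuran-3-carboxylate F4, catalysed by the zerovalent palladium complex Pd(PPh3)4 in THF, comes back to the route at 7.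

Step 12. E selectivity may be incomplete in the addition/Smiles rearrangement/elimination sequence, or the sulfonyl carbanion may deprotonate the enal at its γ-position instead of adding. The fallback makes the C4=C5 alkene by Horner–Wadsworth–Emmons olefination and sets the stereocentre by auxiliary-controlled enolate alkylation. It sets out from 14: triethyl phosphonoacetate and NaH in THF give ethyl (2E,4E)-7-[5-(furan-3-ylmethyl)furan-3-yl]-4-methylhepta-2,4-dienoate F5; i-Bu2AlH at −78 °C gives (2E,4E)-7-[5-(furan-3-ylmethyl)furan-3-yl]-4-methylhepta-2,4-dien-1-ol F6; CBr4 and PPh3 give 4-[(3E,5E)-7-bromo-4-methylhepta-3,5-dien-1-yl]-2-(furan-3-ylmethyl)furan F7. The sodium enolate (NaN(SiMe3)2, THF, −78 °C) of purchased (4R)-4-benzyl-3-propanoyl-1,3-oxazolidin-2-one F8 is alkylated by F7 on the face away from the benzyl group to give (4R)-4-benzyl-3-{(2S,4E,6E)-9-[5-(furan-3-ylmethyl)furan-3-yl]-2,6-dimethylnona-4,6-dienoyl}-1,3-oxazolidin-2-one F9. LiBH4 in wet Et2O removes the auxiliary reductively and comes back to the route at 22.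

Step 18. The thiolate may add in conjugate fashion to the ylidene butenolide or substitute at C4 instead of attacking the methyl carbon, and the basic medium may epimerise the allylic stereocentre by vinylogous deprotonation. The fallback carries the enol oxygen as an allyl ether that is removed under neutral conditions. It sets out from 23 and 24: Mitsunobu O-alkylation of 24 with allyl alcohol (PPh3, DIAD) gives 3-methyl-4-(prop-2-en-1-yloxy)furan-2(5H)-one F10; its C5 lithium dienolate (LiN(i-Pr)2, THF, −78 °C) adds to 23 to give 5-{(2S,4E,6E)-9-[5-(furan-3-ylmethyl)furan-3-yl]-1-hydroxy-2,6-dimethylnona-4,6-dien-1-yl}-3-methyl-4-(prop-2-en-1-yloxy)furan-2(5H)-one F11. MsCl and Et3N give the corresponding secondary methanesulfonate F12, which DBU converts to (5Z)-5-{(2S,4E,6E)-9-[5-(furan-3-ylmethyl)furan-3-yl]-2,6-dimethylnona-4,6-dien-1-ylidene}-3-methyl-4-(prop-2-en-1-yloxy)furan-2(5H)-one F13. The zerovalent palladium complex Pd(PPh3)4 with morpholine as allyl acceptor in THF at rt cleaves the allyl ether and comes back to the route at 29.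

**Further compounds**

F1 | step 3 | furan-3-ylmethanol | OCc1ccoc1
F2 | step 3 | 3-(bromomethyl)furan | BrCc1ccoc1
F3 | step 3 | (furan-3-ylmethyl)zinc bromide | Br[Zn]Cc1ccoc1
F4 | step 3 | ethyl 5-bromofuran-3-carboxylate | CCOC(=O)c1coc(Br)c1
F5 | step 12 | ethyl (2E,4E)-7-[5-(furan-3-ylmethyl)furan-3-yl]-4-methylhepta-2,4-dienoate | CCOC(=O)/C=C/C(C)=C/CCc1coc(Cc2ccoc2)c1
F6 | step 12 | (2E,4E)-7-[5-(furan-3-ylmethyl)furan-3-yl]-4-methylhepta-2,4-dien-1-ol | OC/C=C/C(C)=C/CCc1coc(Cc2ccoc2)c1
F7 | step 12 | 4-[(3E,5E)-7-bromo-4-methylhepta-3,5-dien-1-yl]-2-(furan-3-ylmethyl)furan | BrC/C=C/C(C)=C/CCc1coc(Cc2ccoc2)c1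
F8 | step 12 | (4R)-4-benzyl-3-propanoyl-1,3-oxazolidin-2-one | CCC(=O)N1[C@H](Cc2ccccc2)COC1=O
F9 | step 12 | (4R)-4-benzyl-3-{(2S,4E,6E)-9-[5-(furan-3-ylmethyl)furan-3-yl]-2,6-dimethylnona-4,6-dienoyl}-1,3-oxazolidin-2-one | O=C1OC[C@@H](Cc2ccccc2)N1C(=O)[C@@H](C)C/C=C/C(C)=C/CCc1coc(Cc2ccoc2)c1
F10 | step 18 | 3-methyl-4-(prop-2-en-1-yloxy)furan-2(5H)-one | C=CCOC1=C(C)C(=O)OC1
F11 | step 18 | 5-{(2S,4E,6E)-9-[5-(furan-3-ylmethyl)furan-3-yl]-1-hydroxy-2,6-dimethylnona-4,6-dien-1-yl}-3-methyl-4-(prop-2-en-1-yloxy)furan-2(5H)-one | C=CCOC1=C(C)C(=O)OC1C(O)[C@@H](C)C/C=C/C(C)=C/CCc1coc(Cc2ccoc2)c1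
F12 | step 18 | (2S,4E,6E)-9-[5-(furan-3-ylmethyl)furan-3-yl]-2,6-dimethyl-1-[4-methyl-5-oxo-3-(prop-2-en-1-yloxy)-2,5-dihydrofuran-2-yl]nona-4,6-dien-1-yl methanesulfonate | C=CCOC1=C(C)C(=O)OC1C(OS(C)(=O)=O)[C@@H](C)C/C=C/C(C)=C/CCc1coc(Cc2ccoc2)c1
F13 | step 18 | (5Z)-5-{(2S,4E,6E)-9-[5-(furan-3-ylmethyl)furan-3-yl]-2,6-dimethylnona-4,6-dien-1-ylidene}-3-methyl-4-(prop-2-en-1-yloxy)furan-2(5H)-one | CC1=C(OCC=C)/C(=C/[C@@H](C)C/C=C/C(C)=C/CCc2coc(Cc3ccoc3)c2)OC1=O
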